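**Strategy.** Numbering the six-membered ring C1 (ketone), C2 (amide nitrogen), C3, C4 (carbinol), C5 and C6 (oxirane), the C2–N bond is disconnected first. What remains is a 4-hydroxycyclohexa-2,5-dienone with a mirror plane through C1 and C4, so its C2=C3 and C5=C6 enones are enantiotopic. The key step epoxidises C5=C6 alone, on the face of the C4 hydroxyl, with a chiral ammonium peroxide ion pair: one operation closes the oxirane ring and sets C4, C5 and C6. Its precursor is the para-quinol of a 4-hydroxycinnamate, carried as the tert-butyl ester. The upper amide is then joined at C2 by iodination and copper-catalysed coupling, and the trienamide by a vinylogous Horner–Wadsworth–Emmons reaction.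

Key step: step 3

Assumption: N-benzylcinchonidinium chloride is taken to favour epoxidation of the enone that leads to 5; should it favour the other enone, the pseudo-enantiomeric N-benzylcinchoninium chloride replaces it and nothing else changes.

Remarks on the design:
- The quinol ester is tert-butyl, not methyl. It keeps the small, polar quinol in the organic phase where the chiral ion pair acts, cannot be saponified by aqueous hydroxide, and makes the acrylate a still poorer acceptor.
- A hydride that reduces the side-chain ester cannot spare the C1 ketone. Steps 11 and 12 therefore reduce both carbonyls and re-oxidise both allylic carbinols.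
- In the target the C4 hydroxyl and the oxirane are on the same ring face, configuration (1S,5S,6R).
- Locants C1–C6 in the text follow the ring numbering above. Names use 7-oxabicyclo[4.1.0]heptane numbering, in which ring atoms C6, C1, C2, C3, C4, C5 become positions 1, 2, 3, 4, 5, 6.
- The descriptor of the ring carbinol changes from R in 5 to S from 6 onward only because the C2 substituent changes the CIP priorities; the geometry is the same.

**Route**

Step 1
Reactants: 1 4-hydroxybenzaldehyde; 2 tert-butyl (triphenylphosphoranylidene)acetate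
Product: 3 tert-butyl (E)-3-(4-hydroxyphenyl)prop-2-enoate
Conditions: toluene, 80 °C
Reagents that add atoms: none
Why: Wittig olefination with a stabilised ylide, which tolerates the free phenol and gives the E-alkene.

Step 2
Reactants: 3 tert-butyl (E)-3-(4-hydroxyphenyl)prop-2-enoate
Product: 4 tert-butyl (E)-3-(1-hydroxy-4-oxocyclohexa-2,5-dien-1-yl)prop-2-enoate
Conditions: PhI(OAc)2 (1.1 equiv), MeCN/H2O 3:1, 0 °C
Reagents that add atoms: water, O
Why: Oxidative dearomatisation of a para-substituted phenol by trivalent iodine, in which water captures the activated phenol at the para carbon because the acrylate disfavours positive charge on the side chain.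

Step 3
Reactants: 4 tert-butyl (E)-3-(1-hydroxy-4-oxocyclohexa-2,5-dien-1-yl)prop-2-enoate
Product: 5 tert-butyl (E)-3-[(1S,5R,6R)-5-hydroxy-2-oxo-7-oxabicyclo[4.1.0]hept-3-en-5-yl]prop-2-enoate (hydroxyl syn to the oxirane)
Conditions: tBuOOH (1.05 equiv, in decane), N-benzylcinchonidinium chloride (10 mol%), aq. NaOH (1 M, 0.2 equiv), toluene, 0 °C
Reagents that add atoms: tert-butyl hydroperoxide, CC(C)(C)OO
Why: Proposed new method: the tert-butylperoxide anion, carried into toluene as its chiral ammonium ion pair and hydrogen-bonded to the C4 hydroxyl, adds to C5 on the hydroxyl face and the C6 enolate then displaces tert-butoxide at the O–O bond (Weitz–Scheffer mechanism); the closest known reactions are chiral-ammonium phase-transfer epoxidation of cyclic enones and quinone monoketals and the hydroxyl-directed syn-epoxidation of para-quinols, merged here into an enantiotopic-group selection not yet shown on a para-quinol. The oxirane closes in 3-exo-tet mode. C5 and C6 are set syn to the hydroxyl by the hydrogen-bond delivery and are necessarily cis on the ring, whereas C4 becomes stereogenic only through the choice of enone, which the chiral cation makes because the hydroxyl face has opposite prochirality on C5=C6 and on C2=C3. Group selectivity therefore rests on the catalyst, facial selectivity on the free C4 hydroxyl, and chemoselectivity on the dienone being far more electrophilic than the hindered tert-butyl acrylate, whose bulk also holds 4 in the organic phase and excludes saponification. About one equivalent of oxidant limits bis-epoxidation, and any second epoxidation should consume mainly the minor enantiomer, whose remaining enone is the one the catalyst prefers, so the enantiomeric purity of 5 should rise with conversion.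

Step 4
Reactants: 5 tert-butyl (E)-3-[(1S,5R,6R)-5-hydroxy-2-oxo-7-oxabicyclo[4.1.0]hept-3-en-5-yl]prop-2-enoate
Product: 6 tert-butyl (E)-3-[(1S,5S,6R)-5-hydroxy-3-iodo-2-oxo-7-oxabicyclo[4.1.0]hept-3-en-5-yl]prop-2-enoate
Conditions: I2 (2 equiv), pyridine/CH2Cl2 1:1, 0 °C to rt; aq. Na2S2O3
Reagents that add atoms: iodine, II
Why: Pyridine-mediated α-iodination of an enone (conjugate addition of pyridine, iodination of the enolate, elimination), regiochemically unambiguous because C2=C3 is the only enone left and the acrylate is too poor an acceptor for pyridine.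

Step 5
Reactants: 7 (R)-4-benzyloxazolidin-2-one; 8 hexanoyl chloride
Product: 9 (R)-4-benzyl-3-hexanoyloxazolidin-2-one
Conditions: n-BuLi, THF, −78 °C; then 8, −78 °C to 0 °C
Reagents that add atoms: none
Why: N-acylation of the lithiated oxazolidinone by the acid chloride, the standard attachment of an Evans auxiliary.

Step 6
Reactants: 9 (R)-4-benzyl-3-hexanoyloxazolidin-2-one
Product: 10 (R)-4-benzyl-3-[(2R)-2-methylhexanoyl]oxazolidin-2-one
Conditions: NaN(SiMe3)2, THF, −78 °C; then MeI
Reagents that add atoms: iodomethane, CI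
Why: Evans asymmetric alkylation, in which the chelated Z-sodium enolate is methylated on the face opposite the benzyl group of the (R)-auxiliary, setting the (R)-methyl centre.

Step 7
Reactants: 10 (R)-4-benzyl-3-[(2R)-2-methylhexanoyl]oxazolidin-2-one
Product: 11 (R)-2-methylhexan-1-ol
Conditions: LiBH4, Et2O, H2O (1 equiv), 0 °C
Reagents that add atoms: none
Why: Reductive cleavage of the N-acyloxazolidinone at the exocyclic carbonyl, which returns the auxiliary and does not touch the α-stereocentre.

Step 8
Reactants: 11 (R)-2-methylhexan-1-ol; 12 ethyl 2-(triphenylphosphoranylidene)propanoate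
Product: 14 ethyl (2E,4R)-2,4-dimethyloct-2-enoate, via (R)-2-methylhexanal 13 (not isolated)
Conditions: TEMPO (10 mol%), PhI(OAc)2 (1.1 equiv), CH2Cl2, rt; then 12, rt to 40 °C
Reagents that add atoms: none
Why: Nitroxyl-catalysed oxidation gives the configurationally labile aldehyde under non-basic conditions and the α-methyl stabilised ylide traps it in the same flask (tandem oxidation–Wittig olefination), the trisubstituted alkene forming E as usual for such ylides.

Step 9
Reactants: 14 ethyl (2E,4R)-2,4-dimethyloct-2-enoate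
Product: 15 (2E,4R)-2,4-dimethyloct-2-enamide
Conditions: AlMe3, NH4Cl, toluene, 0 °C to 50 °C; aq. HCl
Reagents that add atoms: ammonium chloride, [NH4+].[Cl-]
Why: Aluminium amide aminolysis of an ester, in which the amidoaluminium reagent formed in the flask attacks the ester carbonyl directly under conditions too weakly basic to disturb the alkene geometry or the γ-stereocentre.

Step 10
Reactants: 6 tert-butyl (E)-3-[(1S,5S,6R)-5-hydroxy-3-iodo-2-oxo-7-oxabicyclo[4.1.0]hept-3-en-5-yl]prop-2-enoate; 15 (2E,4R)-2,4-dimethyloct-2-enamide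
Product: 16 tert-butyl (E)-3-[(1S,5S,6R)-3-[[(2E,4R)-2,4-dimethyloct-2-enoyl]amino]-5-hydroxy-2-oxo-7-oxabicyclo[4.1.0]hept-3-en-5-yl]prop-2-enoate
Conditions: CuI (10 mol%), N,N'-dimethylethylenediamine (20 mol%), K2CO3 (2 equiv), toluene, 60 °C
Reagents that add atoms: none
Why: Copper-catalysed vinylic amidation (Goldberg-type coupling), in which the monovalent copper amidate inserts into the activated C2–I bond of the α-iodoenone and reductive elimination forms the C2–N bond without involving a stereocentre.

Step 11
Reactants: 16 tert-butyl (E)-3-[(1S,5S,6R)-3-[[(2E,4R)-2,4-dimethyloct-2-enoyl]amino]-5-hydroxy-2-oxo-7-oxabicyclo[4.1.0]hept-3-en-5-yl]prop-2-enoate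
Product: 17 (2E,4R)-N-[2,5-dihydroxy-5-[(E)-3-hydroxyprop-1-en-1-yl]-7-oxabicyclo[4.1.0]hept-3-en-3-yl]-2,4-dimethyloct-2-enamide, carbinol C4 and oxirane centres as in 16, both epimers at the new C1 carbinol
Conditions: iBu2AlH (6.5 equiv), CH2Cl2, −78 °C; aq. KNaC4H4O6 (potassium sodium tartrate)
Reagents that add atoms: none
Why: Hydride reduction of the conjugated ester to the allylic alcohol, with the unavoidable 1,2-reduction of the C1 ketone accepted (its epimer mixture is erased in step 12), while the deprotonated amide, the hydroxyl and the oxirane are inert at −78 °C.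

Step 12
Reactants: 17 the triol of step 11
Product: 18 (2E,4R)-N-[(1S,5S,6R)-5-hydroxy-2-oxo-5-[(E)-3-oxoprop-1-en-1-yl]-7-oxabicyclo[4.1.0]hept-3-en-3-yl]-2,4-dimethyloct-2-enamide
Conditions: MnO2 (activated, excess), CH2Cl2, rt
Reagents that add atoms: none
Why: Allylic oxidation by MnO2, which returns both the primary side-chain carbinol and the secondary C1 carbinol (allylic to C2=C3) to carbonyls and cannot oxidise the tertiary C4 hydroxyl.

Step 13
Reactants: 19 cyclopentane-1,3-dione
Product: 20 3-hydroxy-2-nitrocyclopent-2-en-1-one (enol of 2-nitrocyclopentane-1,3-dione)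
Conditions: fuming HNO3, Et2O, 0 °C
Reagents that add atoms: nitric acid, O[N+](=O)[O-]
Why: Electrophilic nitration of the enol of a cyclic 1,3-dione at C2, its only nucleophilic carbon.

Step 14
Reactants: 20 3-hydroxy-2-nitrocyclopent-2-en-1-one
Product: 21 2-amino-3-hydroxycyclopent-2-en-1-one hydrochloride
Conditions: H2 (1 atm), Pd/C, HCl, MeOH, rt
Reagents that add atoms: hydrogen chloride, Cl
Why: Catalytic hydrogenation of the nitro group, with the amine trapped as its hydrochloride to prevent self-condensation of the free 2-amino-1,3-dione.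

Step 15
Reactants: 22 triethyl 4-phosphonocrotonate
Product: 23 (E)-4-(diethoxyphosphoryl)but-2-enoic acid
Conditions: LiOH (1.05 equiv), THF/H2O, 0 °C to rt; then aq. HCl
Reagents that add atoms: lithium hydroxide, [Li+].[OH-]
Why: Saponification of the carboxylic ethyl ester, which is far faster than hydrolysis of the diethyl phosphonate.

Step 16
Reactants: 23 (E)-4-(diethoxyphosphoryl)but-2-enoic acid; 21 2-amino-3-hydroxycyclopent-2-en-1-one hydrochloride
Product: 24 diethyl [(E)-4-[(2-hydroxy-5-oxocyclopent-1-en-1-yl)amino]-4-oxobut-2-en-1-yl]phosphonate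
Conditions: EDC·HCl, 1-hydroxybenzotriazole, N-methylmorpholine, DMF, 0 °C to rt
Reagents that add atoms: none
Why: Carbodiimide amide coupling through the hydroxybenzotriazole active ester, any O-acylated enol rearranging to the more stable N-acyl compound by O-to-N acyl transfer.

Step 17
Reactants: 18 the enal of step 12; 24 diethyl [(E)-4-[(2-hydroxy-5-oxocyclopent-1-en-1-yl)amino]-4-oxobut-2-en-1-yl]phosphonate
Product: 25 (2E,4R)-N-[(1S,5S,6R)-5-hydroxy-5-[(1E,3E,5E)-7-[(2-hydroxy-5-oxocyclopent-1-en-1-yl)amino]-7-oxohepta-1,3,5-trien-1-yl]-2-oxo-7-oxabicyclo[4.1.0]hept-3-en-3-yl]-2,4-dimethyloct-2-enamide (CNP0259711.1)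
Conditions: 24 (1.5 equiv), LiN(SiMe3)2 (2 equiv per 24), THF, −78 °C; then 18, −78 °C to −20 °C; aq. NaH2PO4
Reagents that add atoms: none
Why: Vinylogous Horner–Wadsworth–Emmons olefination, in which the enolate-protected phosphonate carbanion adds to the aldehyde through the carbon next to phosphorus and loses diethyl phosphate to form the new alkene E, completing the all-E triene.

**Compound list**

1 | 4-hydroxybenzaldehyde | O=Cc1ccc(O)cc1 | starting material
2 | tert-butyl (triphenylphosphoranylidene)acetate | CC(C)(C)OC(=O)C=P(c1ccccc1)(c1ccccc1)c1ccccc1 | starting material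
3 | tert-butyl (E)-3-(4-hydroxyphenyl)prop-2-enoate | CC(C)(C)OC(=O)/C=C/c1ccc(O)cc1 | intermediate
4 | tert-butyl (E)-3-(1-hydroxy-4-oxocyclohexa-2,5-dien-1-yl)prop-2-enoate | CC(C)(C)OC(=O)/C=C/C1(O)C=CC(=O)C=C1 | intermediate
5 | tert-butyl (E)-3-[(1S,5R,6R)-5-hydroxy-2-oxo-7-oxabicyclo[4.1.0]hept-3-en-5-yl]prop-2-enoate | C1=C[C@@](O)(/C=C/C(=O)OC(C)(C)C)[C@@H]2O[C@@H]2C1=O | intermediate
6 | tert-butyl (E)-3-[(1S,5S,6R)-5-hydroxy-3-iodo-2-oxo-7-oxabicyclo[4.1.0]hept-3-en-5-yl]prop-2-enoate | IC1=C[C@@](O)(/C=C/C(=O)OC(C)(C)C)[C@@H]2O[C@@H]2C1=O | intermediate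
7 | (R)-4-benzyloxazolidin-2-one | O=C1N[C@H](Cc2ccccc2)CO1 | starting material
8 | hexanoyl chloride | CCCCCC(=O)Cl | starting material
9 | (R)-4-benzyl-3-hexanoyloxazolidin-2-one | CCCCCC(=O)N1[C@H](Cc2ccccc2)COC1=O | intermediate
10 | (R)-4-benzyl-3-[(2R)-2-methylhexanoyl]oxazolidin-2-one | CCCC[C@@H](C)C(=O)N1[C@H](Cc2ccccc2)COC1=O | intermediate
11 | (R)-2-methylhexan-1-ol | CCCC[C@@H](C)CO | intermediate
12 | ethyl 2-(triphenylphosphoranylidene)propanoate | CCOC(=O)C(C)=P(c1ccccc1)(c1ccccc1)c1ccccc1 | starting material
13 | (R)-2-methylhexanal | CCCC[C@@H](C)C=O | intermediate (not isolated)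
14 | ethyl (2E,4R)-2,4-dimethyloct-2-enoate | CCCC[C@@H](C)/C=C(\C)C(=O)OCC | intermediate
15 | (2E,4R)-2,4-dimethyloct-2-enamide | CCCC[C@@H](C)/C=C(\C)C(N)=O | intermediate
16 | tert-butyl (E)-3-[(1S,5S,6R)-3-[[(2E,4R)-2,4-dimethyloct-2-enoyl]amino]-5-hydroxy-2-oxo-7-oxabicyclo[4.1.0]hept-3-en-5-yl]prop-2-enoate | CCCC[C@@H](C)/C=C(\C)C(=O)NC1=C[C@@](O)(/C=C/C(=O)OC(C)(C)C)[C@@H]2O[C@@H]2C1=O | intermediate
17 | (2E,4R)-N-[2,5-dihydroxy-5-[(E)-3-hydroxyprop-1-en-1-yl]-7-oxabicyclo[4.1.0]hept-3-en-3-yl]-2,4-dimethyloct-2-enamide, ring centres of 16 retained, both C1 epimers | CCCC[C@@H](C)/C=C(\C)C(=O)NC1=C[C@@](O)(/C=C/CO)[C@@H]2O[C@@H]2C1O | intermediate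
18 | (2E,4R)-N-[(1S,5S,6R)-5-hydroxy-2-oxo-5-[(E)-3-oxoprop-1-en-1-yl]-7-oxabicyclo[4.1.0]hept-3-en-3-yl]-2,4-dimethyloct-2-enamide | CCCC[C@@H](C)/C=C(\C)C(=O)NC1=C[C@@](O)(/C=C/C=O)[C@@H]2O[C@@H]2C1=O | intermediate
19 | cyclopentane-1,3-dione | O=C1CCC(=O)C1 | starting material
20 | 3-hydroxy-2-nitrocyclopent-2-en-1-one | O=C1CCC(O)=C1[N+](=O)[O-] | intermediate
21 | 2-amino-3-hydroxycyclopent-2-en-1-one hydrochloride | NC1=C(O)CCC1=O.Cl | intermediate
22 | triethyl 4-phosphonocrotonate | CCOC(=O)/C=C/CP(=O)(OCC)OCC | starting material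
23 | (E)-4-(diethoxyphosphoryl)but-2-enoic acid | OC(=O)/C=C/CP(=O)(OCC)OCC | intermediate
24 | diethyl [(E)-4-[(2-hydroxy-5-oxocyclopent-1-en-1-yl)amino]-4-oxobut-2-en-1-yl]phosphonate | CCOP(=O)(OCC)C/C=C/C(=O)NC1=C(O)CCC1=O | intermediate
25 | (2E,4R)-N-[(1S,5S,6R)-5-hydroxy-5-[(1E,3E,5E)-7-[(2-hydroxy-5-oxocyclopent-1-en-1-yl)amino]-7-oxohepta-1,3,5-trien-1-yl]-2-oxo-7-oxabicyclo[4.1.0]hept-3-en-3-yl]-2,4-dimethyloct-2-enamide | CCCC[C@@H](C)/C=C(\C)C(=O)NC1=C[C@@](O)(/C=C/C=C/C=C/C(=O)NC2=C(O)CCC2=O)[C@@H]2O[C@@H]2C1=O | target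

**Step count**

Total: 17 steps. Longest linear sequence: 9 steps (steps 5, 6, 7, 8, 9, 10, 11, 12, 17). The line from 4-hydroxybenzaldehyde is 8 steps and the phosphonate branch joins after 4 steps.

**Steps most likely to fail**

1. Step 3 (the labelled step). The chiral ammonium ion pair may discriminate too weakly between the two enones, or uncatalysed epoxidation may compete, so that 5 forms with low enantiomeric purity. Fallback with known chemistry, resolution in place of catalytic group selection: setting out from 4, hydroxyl-directed epoxidation with tBuOOH and catalytic benzyltrimethylammonium hydroxide in THF at 0 °C should give the racemic syn-epoxy quinol F1. Preparative chromatography on a chiral stationary phase (amylose tris(3,5-dimethylphenylcarbamate), hexane/2-propanol) then separates the enantiomers, and the (1S,5R,6R)-enantiomer rejoins the route as 5.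

2. Step 10. Base-induced degradation of the γ-hydroxy α-iodo epoxy enone (oxirane opening, loss of iodide) may outpace the C–N coupling at the temperature it needs. Fallback, with the carbonyl removed before the coupling and not after it: setting out from 6, iBu2AlH in CH2Cl2 at −78 °C should give the iodo triol F2, in which the ester has become the primary allylic alcohol and the C1 ketone a carbinol (both epimers). This base-stable vinyl iodide is then coupled with 15 under CuI, N,N'-dimethylethylenediamine and K2CO3 in toluene at 80 °C. That gives 17 directly, where the route is rejoined before the MnO2 oxidation.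

3. Step 17. The doubly deprotonated phosphonate may be protonated by the N–H and O–H groups of 18, or may add too slowly, so that base-mediated decomposition of the epoxy ketone and erosion of E-selectivity take over. Fallback, with the acidic cyclopentenone unit attached last by amide formation: setting out from 23, allyl bromide and K2CO3 in DMF should give allyl (E)-4-(diethoxyphosphoryl)but-2-enoate F3. Its monoanion (LiN(SiMe3)2, one equivalent, THF, −78 °C) is combined with 18 to give the all-E triene allyl ester F4. Pd(PPh3)4 (zerovalent palladium, catalytic) with N-methylaniline as allyl acceptor in THF should free the trienoic acid F5 under neutral conditions. Coupling of F5 with 21 (EDC·HCl, 1-hydroxybenzotriazole, N-methylmorpholine, DMF) returns to the route at the target 25.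

**Further compounds**

F1 | step 3 | racemic tert-butyl (E)-3-(syn-5,6-epoxy-4-hydroxy-1-oxocyclohex-2-en-4-yl)prop-2-enoate (5 and its enantiomer, 1:1) | C1=C[C@@](O)(/C=C/C(=O)OC(C)(C)C)[C@@H]2O[C@@H]2C1=O.C1=C[C@](O)(/C=C/C(=O)OC(C)(C)C)[C@H]2O[C@H]2C1=O
F2 | step 10 | 5-[(E)-3-hydroxyprop-1-en-1-yl]-3-iodo-7-oxabicyclo[4.1.0]hept-3-ene-2,5-diol, ring centres of 6 retained, both C1 epimers | IC1=C[C@@](O)(/C=C/CO)[C@@H]2O[C@@H]2C1O
F3 | step 17 | allyl (E)-4-(diethoxyphosphoryl)but-2-enoate | C=CCOC(=O)/C=C/CP(=O)(OCC)OCC
F4 | step 17 | allyl (2E,4E,6E)-7-[(1S,5S,6R)-3-[[(2E,4R)-2,4-dimethyloct-2-enoyl]amino]-5-hydroxy-2-oxo-7-oxabicyclo[4.1.0]hept-3-en-5-yl]hepta-2,4,6-trienoate | CCCC[C@@H](C)/C=C(\C)C(=O)NC1=C[C@@](O)(/C=C/C=C/C=C/C(=O)OCC=C)[C@@H]2O[C@@H]2C1=O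
F5 | step 17 | (2E,4E,6E)-7-[(1S,5S,6R)-3-[[(2E,4R)-2,4-dimethyloct-2-enoyl]amino]-5-hydroxy-2-oxo-7-oxabicyclo[4.1.0]hept-3-en-5-yl]hepta-2,4,6-trienoic acid | CCCC[C@@H](C)/C=C(\C)C(=O)NC1=C[C@@](O)(/C=C/C=C/C=C/C(=O)O)[C@@H]2O[C@@H]2C1=O
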